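**Time of reading.** The flask is read at 12 h, yet alder stops at 2.50 h, so I must know how much E is left that late.

| setting | alder | ash | flask |
|---|---|---|---|
| Q | 43 mM | 43 mM | 43 mM |
| E | 1.05 equiv | 0.53 equiv | 1.05 equiv |
| remark | the very flask that is asked about, followed so far | run made earlier |  |
| time |  |  | 12 h |

| run | time / h | D / % | L / % | Q / % |
|---|---|---|---|---|
| alder | 0.500 | 2.6 | 1.4 | 96.6 |
| alder | 1.00 | 4.6 | 2.5 | 92.4 |
| alder | 1.33 | 5.7 | 2.6 | 91.6 |
| alder | 2.00 | 8.1 | 3.6 | 88.4 |
| alder | 2.50 | 9.6 | 4.4 | 85.7 |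
| ash | 0.417 | 1.4 | 0.3 | 98.2 |
| ash | 1.33 | 2.9 | 2.0 | 95.6 |
| ash | 2.00 | 5.1 | 2.1 | 93.6 |
| ash | 3.00 | 6.4 | 3.2 | 90.4 |
| ash | 5.00 | 8.9 | 4.7 | 86.5 |

(scatter of a reading: 0.3 percentage points)

- the earlier runs were read with a standard deviation of 0.3 percentage points

* concentration of D at 12 h, in mM
* concentration of L at 12 h, in mM

**Rate as gauge.** I take minus the logarithm of the fraction of Q left to climb at a rate r proportional to E, a pseudo-first-order rate. Alder converted 7.10% of its Q (D plus L) by 1.00 h and 14.0% by 2.50 h. So r reads 0.0736 h⁻¹ over the first span and 0.0515 h⁻¹ over the second. Between the midpoints E therefore reads as falling to 0.699 of its value, less than the 0.933 that one-for-one use by Q accounts for, so I take E to be lost another way as well.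

**Halving time.** I take that loss as second order in E: ash, with half the E over twice the time, converted 13.6%, close to alder's 14.0%. The fraction of E left is then one over one plus t/τ. Alder's two rates give 2.40 h for τ, the time in which E halves, and τ goes inversely with the E charged. The starting rate is 0.0890 h⁻¹.

**At the reading.** At 12 h I expect E at 0.167 of its charge and Q converted 0.318. With D's read share of 0.686, that is 0.218 as D and 0.0999 as L, or 9.37 mM and 4.30 mM. The forecast, holding that “the reaction is first order in E and in Q”, says 13.3 mM and 6.3 mM, higher than mine.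

**The flask.** It gives 9.08 mM of D and 4.54 mM of L.

    Q + E → L (k = 0.600 M⁻¹ h⁻¹)
    2 E → J (k = 2.50 M⁻¹ h⁻¹)
    Q + E → D (k = 1.20 M⁻¹ h⁻¹)

At 12.0 h the flask holds 17% of its E, a species never read, where τ gave 16.7%. For the neighbour charged with 2.60 equiv, τ shrinks to 0.968 h, which puts E at 7.47% of its charge at 12 h; that neighbour holds 9.3%.

Readings and results were generated by integration for substances that don't exist; scatter was added.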